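**Retrosynthetic overview**
1. End-game, functional groups only: the 19-OAc comes from selective acetylation of the 3,19-diol acid. The axial 3-OH comes from a C19-OH-directed reduction of a 3-ketone. The C7=C8(–C17) unit comes from kinetic enol triflate formation and methyl coupling at a C8 ketone.
2. Key disconnection: C11–C12 together with C9–C10 and C4–C5. Bicyclic keto ester 18 goes back to acyclic epoxy vinyl ketone 13 (C14, two stereocentres) plus silyl dienolate 16 of methyl senecioate (C5). Ring A (C4–C5) forms first, then ring B (C9–C10), both in that step.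
3. Enabling feature: in ring B the methyl-bearing alkene carbon C8 is bonded to C9, and C9 carries side-chain carbon C11. With C8 written as C=O, the triad C11–C9–C8 is the β-carbon, α-carbon and carbonyl of a vinyl ketone. C11 therefore accepts C12, and the enol ether created at C8=C9 is the nucleophile that closes ring B on C10.
4. Logic copied from biosynthesis: C11–C12 is the junction between the C15 chain and the last C5 unit (the prenyl-transfer bond). It is followed by an A→B cationic cyclisation of the polyene, here epoxide-initiated.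
5. Compound 13 comes from a vinyl Grignard addition to a Weinreb amide, Sharpless epoxidation of a Z-allylic alcohol (the only source of chirality), and B-alkyl Suzuki coupling of diene ester 4 with Z-iodide 7.

Key step: step 10

Remark: positions are given in labdane numbering (decalin C1–C10, side chain C11–C16, C17 on C8, C18 = equatorial CH3 and C19 = axial CH2O on C4, C20 on C10). Compounds 1, 2, 5, 14 and all named reagents are taken as commercial.

**Step 1**
Reactants: 1 methyl 4-oxobutanoate; 2 2-(triphenylphosphoranylidene)propanal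
Product: 3 methyl (E)-5-methyl-6-oxohex-4-enoate
Conditions: toluene, 80 °C
Reagents that add atoms: none
Why: Wittig olefination with a stabilised α-branched ylide should give the E-trisubstituted enal (the later E-C5=C10 alkene), and the aldehyde of 1 reacts far faster than its ester.

**Step 2**
Reactants: 3 methyl (E)-5-methyl-6-oxohex-4-enoate
Product: 4 methyl (E)-5-methylhepta-4,6-dienoate
Conditions: MePPh3Br, NaHMDS, THF, −78 → 0 °C
Reagents that add atoms: methyltriphenylphosphonium bromide, C[P+](c1ccccc1)(c1ccccc1)c1ccccc1.[Br-]
Why: Wittig methylenation of the enal aldehyde is faster than any attack on the ester and leaves the E-alkene untouched.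

**Step 3**
Reactants: 5 prop-2-yn-1-ol
Product: 7 (Z)-3-iodo-2-methylprop-2-en-1-ol, via alkenylmagnesium chelate 6 (not isolated)
Conditions: MeMgBr (2.5 equiv), CuI (10 mol %), THF, −10 °C → rt; then I2, −10 °C; H2O
Reagents that add atoms: methylmagnesium bromide, C[Mg]Br; iodine, II
Why: Copper-catalysed, alkoxide-directed anti-carbomagnesiation puts methyl on the internal carbon and magnesium cis to CH2O in a five-membered chelate, and iodinolysis with retention should give the Z-iodide that later holds C19 cis to C2.

**Step 4**
Reactants: 4 methyl (E)-5-methylhepta-4,6-dienoate; 7 (Z)-3-iodo-2-methylprop-2-en-1-ol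
Product: 9 methyl (4E,8Z)-10-hydroxy-5,9-dimethyldeca-4,8-dienoate, via B-alkyl-9-BBN 8 (not isolated)
Conditions: 9-BBN, THF, 0 °C → rt; then 7, PdCl2(dppf) (5 mol %), AsPh3, Cs2CO3, DMF–H2O, rt
Reagents that add atoms: none
Why: Hydroboration with 9-BBN is selective for the monosubstituted terminus of the diene, and the B-alkyl Suzuki–Miyaura coupling proceeds with retention at the alkenyl iodide, so both alkene geometries are carried over.

**Step 5**
Reactants: 9 methyl (4E,8Z)-10-hydroxy-5,9-dimethyldeca-4,8-dienoate
Product: 10 (4E,8Z)-10-hydroxy-N-methoxy-N,5,9-trimethyldeca-4,8-dienamide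
Conditions: MeNH(OMe)·HCl, iPrMgCl (excess), THF, −20 → 0 °C
Reagents that add atoms: N,O-dimethylhydroxylamine hydrochloride, CNOC.Cl
Why: Weinreb amide formation by aminolysis of the ester with the magnesium amide tolerates the allylic alkoxide and both alkenes, and it is done before the epoxide is present.

**Step 6**
Reactants: 10 (4E,8Z)-10-hydroxy-N-methoxy-N,5,9-trimethyldeca-4,8-dienamide
Product: 11 (E)-7-[(2R,3S)-3-(hydroxymethyl)-3-methyloxiran-2-yl]-N-methoxy-N,5-dimethylhept-4-enamide
Conditions: Ti(OiPr)4 (cat.), L-(+)-DET (cat.), TBHP, 4 Å MS, CH2Cl2, −20 °C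
Reagents that add atoms: tert-butyl hydroperoxide, CC(C)(C)OO
Why: Sharpless asymmetric epoxidation touches only the allylic-alcohol alkene, and with L-(+)-tartrate the syn oxygen transfer to the Z-alkene should set C3 (R) and C4 (S), with CH2OH cis to the chain.

**Step 7**
Reactants: 11 epoxy alcohol
Product: 12 (E)-7-[(2R,3S)-3-{[(tert-butyldimethylsilyl)oxy]methyl}-3-methyloxiran-2-yl]-N-methoxy-N,5-dimethylhept-4-enamide
Conditions: TBSCl, imidazole, CH2Cl2, 0 °C → rt
Reagents that add atoms: tert-butyldimethylsilyl chloride, CC(C)(C)[Si](C)(C)Cl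
Why: Silyl ether formation gives a non-participating, poorly chelating group next to the epoxide, whereas an ester here would open the epoxide by neighbouring-group attack in step 10.

**Step 8**
Reactants: 12 silyl-protected epoxy Weinreb amide
Product: 13 (E)-9-[(2R,3S)-3-{[(tert-butyldimethylsilyl)oxy]methyl}-3-methyloxiran-2-yl]-7-methylnona-1,6-dien-3-one
Conditions: vinylMgBr, THF, −40 → 0 °C; inverse quench into cold dilute aqueous acid; used at once
Reagents that add atoms: vinylmagnesium bromide, C=C[Mg]Br
Why: The Weinreb ketone synthesis stops after one addition, the trisubstituted epoxide is inert to the Grignard reagent at low temperature, and the acidic inverse quench keeps the liberated amine from adding to the enone.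

**Step 9**
Reactants: 14 methyl 3-methylbut-2-enoate
Product: 16 tert-butyl[(1-methoxy-3-methylbuta-1,3-dien-1-yl)oxy]dimethylsilane, via lithium dienolate 15 (not isolated)
Conditions: LDA, THF–DMPU, −78 °C; TBSCl, −78 °C → rt
Reagents that add atoms: tert-butyldimethylsilyl chloride, CC(C)(C)[Si](C)(C)Cl
Why: Kinetic γ-deprotonation of the senecioate and O-silylation in the presence of DMPU (silyl ketene acetal formation) give the dienolate, whose acetal geometry is of no consequence.

**Step 10**
Reactants: 13 epoxy vinyl ketone; 16 silyl dienolate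
Product: 18 bicyclic 8-keto ester (3R,4R,5S,9S,10R; 3-OH equatorial; C19 axial; side chain equatorial), via acyclic silyl enol ether 17 (not isolated)
Conditions: 16 (1.05 equiv), Eu(fod)3 (5 mol %), CH2Cl2, 0 °C; then MeAlCl2 (3 equiv), −94 °C; H2O quench
Reagents that add atoms: none
Why: Proposed new method: a union-triggered polyene cyclisation: the Eu(III)-activated vinyl ketone of 13 is attacked at its β-carbon C11 by the γ-carbon C12 of silyl dienolate 16 (vinylogous Mukaiyama–Michael addition with silyl transfer to the ketone oxygen), which makes the C11–C12 bond and turns the electron-poor C9=C11 alkene into the nucleophilic silyl enol ether C8(OTBS)=C9 of 17; MeAlCl2 then ionises the epoxide at C4, C5=C10 attacks C4, C9 attacks the C10 cation, and loss of the silyl group leaves the C8 ketone. The closest known reaction types are the Lewis-acid-catalysed Mukaiyama–Michael addition of ketene silyl acetals to enones that stops at the silyl enol ether, the γ-selective reaction of O-silyl dienolates with soft carbon electrophiles, and the MeAlCl2-promoted epoxide-initiated polyene cyclisation terminated by a silyl enol ether; what is new is that the terminator is created by the fragment union in the same flask. Ring A closes by 6-endo opening of the epoxide at C4 (6-endo-trig at C5=C10) and ring B by 6-endo-trig attack of the enol ether C8=C9 on C10, through a chair–chair array. C3 keeps the configuration from step 6 and holds its O–Al group equatorial, which selects the alkene face; C4 is formed with inversion, so that the Z-derived CH2OTBS ends axial; C5 and C10 follow from anti addition across the E-alkene (trans ring fusion, C20 syn to C19); C9 follows from the Z-enol ether in the chair and, being α to the ketone, is corrected by equilibration to the equatorial side chain; the E-C13=C14 alkene follows from the s-trans dienolate. The step needs 1,4- and γ-selectivity in the union and activation of the enone before the epoxide: the first is secured by the unsubstituted CH2 terminus of the vinyl ketone and the gain of the conjugated enoate, the second by the more basic and open ketone oxygen, the mild Eu(fod)3, the shielding of the epoxide by the neighbouring CH2OTBS group, and the use of only one equivalent of 16, so that no free dienolate meets the activated epoxide.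

**Step 11**
Reactants: 18 bicyclic 8-keto ester
Product: 20 C7=C8 enol triflate (3R,4R,5S,9S,10R), via dilithio enolate alkoxide 19 (not isolated)
Conditions: LDA (2.1 equiv), THF, −78 °C; Comins' reagent, −78 °C
Reagents that add atoms: N-(5-chloropyridin-2-yl)bis(trifluoromethanesulfonimide), FC(F)(F)S(=O)(=O)N(c1ccc(Cl)cn1)S(=O)(=O)C(F)(F)F
Why: After the first equivalent of base is taken up by the 3-OH, kinetic deprotonation occurs at the open C7 methylene rather than at the tertiary C9–H next to quaternary C10, and O-sulfonylation at −78 °C (enol triflate formation) fixes the alkene at C7=C8 as in any keto ester.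

**Step 12**
Reactants: 20 enol triflate
Product: 21 methyl ester of the 3-equatorial alcohol with C7=C8 and the C17 methyl in place (3R,4R,5S,9R,10S)
Conditions: Me2Zn (3 equiv), Pd(PPh3)4 (5 mol %), THF, 0 °C → rt
Reagents that add atoms: dimethylzinc, C[Zn]C
Why: Negishi cross-coupling of the alkenyl triflate replaces OTf by the C17 methyl without moving the alkene, and the ester, enoate and silyl ether are inert to the organozinc reagent.

**Step 13**
Reactants: 21 3-equatorial alcohol
Product: 22 3-ketone (4R,5S,9R,10S)
Conditions: Dess–Martin periodinane, CH2Cl2, 0 °C → rt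
Reagents that add atoms: none
Why: Dess–Martin oxidation of the only free hydroxyl is neutral and leaves both alkenes and the β-silyloxy group (no α-hydrogen at C4, hence no elimination) untouched.

**Step 14**
Reactants: 22 3-ketone
Product: 23 19-hydroxy 3-ketone (4R,5S,9R,10S)
Conditions: HF·pyridine, THF–pyridine, 0 °C → rt
Reagents that add atoms: none
Why: Desilylation with buffered acidic fluoride frees the C19 hydroxyl without the basic conditions that would start a retro-aldol loss of formaldehyde from the β-hydroxy ketone.

**Step 15**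
Reactants: 23 19-hydroxy 3-ketone
Product: 25 3,19-diol methyl ester (3S,4R,5S,9R,10S; 3-OH axial), via alkoxydiacetoxyborohydride 24 (not isolated)
Conditions: Me4NBH(OAc)3, MeCN–AcOH, −30 °C
Reagents that add atoms: none
Why: In the Evans–Saksena hydroxyl-directed reduction the axial C19–O–B–H unit reaches the C3 carbonyl only from the face that carries C19 (six-membered transition state), so hydrogen enters on that face and the new 3-OH is axial and anti to C19, while the reagent does not reduce undirected ketones or the enoate.

**Step 16**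
Reactants: 25 3,19-diol methyl ester
Product: 26 3,19-diol acid (3S,4R,5S,9R,10S)
Conditions: LiOH, THF–MeOH–H2O, 50 °C; then aq. HCl to pH 3
Reagents that add atoms: lithium hydroxide, [Li+].[OH-]
Why: Saponification of the β,β-disubstituted enoate is done before the acetate is present, so no ester differentiation is needed and no stereocentre is at risk.

**Step 17**
Reactants: 26 3,19-diol acid
Product: 28 target CNP0325522.1, via C15 mixed anhydride 27 (not isolated)
Conditions: Ac2O (2.2 equiv), pyridine, 0 °C; then H2O–pyridine, rt
Reagents that add atoms: acetic anhydride, CC(=O)OC(C)=O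
Why: Selective acylation takes the primary C19-OH and leaves the axial secondary 3-OH flanked by quaternary C4, aqueous pyridine hydrolyses the transient mixed anhydride at C15, and acyl migration is excluded because O3 and C19 are trans-diaxial.

**Compound list**
1 | methyl 4-oxobutanoate | COC(=O)CCC=O | starting material
2 | 2-(triphenylphosphoranylidene)propanal | CC(C=O)=P(c1ccccc1)(c1ccccc1)c1ccccc1 | starting material
3 | methyl (E)-5-methyl-6-oxohex-4-enoate | COC(=O)CC/C=C(\C)C=O | intermediate
4 | methyl (E)-5-methylhepta-4,6-dienoate | COC(=O)CC/C=C(\C)C=C | intermediate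
5 | prop-2-yn-1-ol | C#CCO | starting material
6 | bromomagnesium (Z)-3-(bromomagnesio)-2-methylprop-2-en-1-olate (chelate, not isolated) | Br[Mg]OC/C(C)=C\[Mg]Br | intermediate
7 | (Z)-3-iodo-2-methylprop-2-en-1-ol | OC/C(C)=C\I | intermediate
8 | methyl (E)-7-(9-borabicyclo[3.3.1]nonan-9-yl)-5-methylhept-4-enoate (not isolated) | COC(=O)CC/C=C(\C)CCB1C2CCCC1CCC2 | intermediate
9 | methyl (4E,8Z)-10-hydroxy-5,9-dimethyldeca-4,8-dienoate | COC(=O)CC/C=C(\C)CC/C=C(/C)CO | intermediate
10 | (4E,8Z)-10-hydroxy-N-methoxy-N,5,9-trimethyldeca-4,8-dienamide | CON(C)C(=O)CC/C=C(\C)CC/C=C(/C)CO | intermediate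
11 | (E)-7-[(2R,3S)-3-(hydroxymethyl)-3-methyloxiran-2-yl]-N-methoxy-N,5-dimethylhept-4-enamide | CON(C)C(=O)CC/C=C(\C)CC[C@H]1O[C@@]1(C)CO | intermediate
12 | TBS ether of 11 | CON(C)C(=O)CC/C=C(\C)CC[C@H]1O[C@@]1(C)CO[Si](C)(C)C(C)(C)C | intermediate
13 | (E)-9-[(2R,3S)-3-{[(tert-butyldimethylsilyl)oxy]methyl}-3-methyloxiran-2-yl]-7-methylnona-1,6-dien-3-one | C=CC(=O)CC/C=C(\C)CC[C@H]1O[C@@]1(C)CO[Si](C)(C)C(C)(C)C | intermediate
14 | methyl 3-methylbut-2-enoate | COC(=O)C=C(C)C | starting material
15 | lithium dienolate of 14 (not isolated) | [Li+].[O-]C(OC)=CC(C)=C | intermediate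
16 | tert-butyl[(1-methoxy-3-methylbuta-1,3-dien-1-yl)oxy]dimethylsilane (acetal geometry not defined) | C=C(C)C=C(OC)O[Si](C)(C)C(C)(C)C | intermediate
17 | acyclic union product: (13E)-enoate, (8Z)-TBS enol ether, (5E)-alkene, (3R,4S)-epoxide (not isolated) | COC(=O)/C=C(\C)CC/C=C(\O[Si](C)(C)C(C)(C)C)CC/C=C(\C)CC[C@H]1O[C@@]1(C)CO[Si](C)(C)C(C)(C)C | intermediate
18 | methyl (13E)-19-(TBS-oxy)-3-hydroxy-8-oxo-17-norlabd-13-en-15-oate, (3R,4R,5S,9S,10R); trans-decalin, 3-OH equatorial, C19 axial syn to C20, side chain equatorial | CC(C)(C)[Si](C)(C)OC[C@@]1(C)[C@H]2CCC(=O)[C@@H](CC/C(C)=C/C(=O)OC)[C@]2(C)CC[C@H]1O | intermediate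
19 | dilithium C7=C8 enolate / C3 alkoxide of 18 (not isolated) | [Li+].[Li+].CC(C)(C)[Si](C)(C)OC[C@@]1(C)[C@H]2CC=C([O-])[C@@H](CC/C(C)=C/C(=O)OC)[C@]2(C)CC[C@H]1[O-] | intermediate
20 | C7=C8 enol triflate of 18, (3R,4R,5S,9S,10R) | CC(C)(C)[Si](C)(C)OC[C@@]1(C)[C@H]2CC=C(OS(=O)(=O)C(F)(F)F)[C@@H](CC/C(C)=C/C(=O)OC)[C@]2(C)CC[C@H]1O | intermediate
21 | methyl (13E)-19-(TBS-oxy)-3-hydroxylabda-7,13-dien-15-oate, (3R,4R,5S,9R,10S), 3-OH equatorial | CC(C)(C)[Si](C)(C)OC[C@@]1(C)[C@H]2CC=C(C)[C@@H](CC/C(C)=C/C(=O)OC)[C@]2(C)CC[C@H]1O | intermediate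
22 | methyl (13E)-19-(TBS-oxy)-3-oxolabda-7,13-dien-15-oate, (4R,5S,9R,10S) | CC(C)(C)[Si](C)(C)OC[C@@]1(C)[C@H]2CC=C(C)[C@@H](CC/C(C)=C/C(=O)OC)[C@]2(C)CCC1=O | intermediate
23 | methyl (13E)-19-hydroxy-3-oxolabda-7,13-dien-15-oate, (4R,5S,9R,10S) | OC[C@@]1(C)[C@H]2CC=C(C)[C@@H](CC/C(C)=C/C(=O)OC)[C@]2(C)CCC1=O | intermediate
24 | tetramethylammonium C19-alkoxy(diacetoxy)borohydride of 23 (not isolated) | C[N+](C)(C)C.CC(=O)O[BH-](OC(C)=O)OC[C@@]1(C)[C@H]2CC=C(C)[C@@H](CC/C(C)=C/C(=O)OC)[C@]2(C)CCC1=O | intermediate
25 | methyl (13E)-3,19-dihydroxylabda-7,13-dien-15-oate, (3S,4R,5S,9R,10S), 3-OH axial | OC[C@@]1(C)[C@H]2CC=C(C)[C@@H](CC/C(C)=C/C(=O)OC)[C@]2(C)CC[C@@H]1O | intermediate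
26 | (13E)-3,19-dihydroxylabda-7,13-dien-15-oic acid, (3S,4R,5S,9R,10S) | OC[C@@]1(C)[C@H]2CC=C(C)[C@@H](CC/C(C)=C/C(=O)O)[C@]2(C)CC[C@@H]1O | intermediate
27 | 19-acetate, C15 acetic mixed anhydride of 26 (not isolated) | CC(=O)OC[C@@]1(C)[C@H]2CC=C(C)[C@@H](CC/C(C)=C/C(=O)OC(C)=O)[C@]2(C)CC[C@@H]1O | intermediate
28 | (13E)-19-acetoxy-3-hydroxylabda-7,13-dien-15-oic acid, (3S,4R,5S,9R,10S), CNP0325522.1 | CC(=O)OC[C@@]1(C)[C@H]2CC=C(C)[C@@H](CC/C(C)=C/C(=O)O)[C@]2(C)CC[C@@H]1O | target

**Step count and risks**
Total step count: 17. Longest linear sequence: 15 (steps 1, 2, 4–8, 10–17).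

Steps most likely to fail:

Step 10 (labelled step).
- What may go wrong: the dienolate may attack through its α-carbon or add as a diene in a [4+2] sense. The epoxide may ionise before the union, giving an interrupted or oxygen-trapped cyclisation. The silyl enol ether may be lost by protodesilylation before ring B closes.
- Fallback (known chemistry, rings first and union second): it sets out from 13 and returns at 18. Conjugate addition of (phenylthio)trimethylsilane to 13 gives the β-phenylthio trimethylsilyl enol ether F1. Its MeAlCl2-promoted, enol-ether-terminated epoxy-polyene cyclisation, with no second component present, gives the bicyclic β-phenylthio ketone F2. One equivalent of mCPBA gives the sulfoxide F3, which on warming over CaCO3 undergoes β-elimination to the 9(11)-methylene 8-ketone F4. A conventional TiCl4-promoted vinylogous Mukaiyama–Michael addition of 16 to F4, followed by equilibration at C9, forms the same C11–C12 bond on the finished decalin and gives 18.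

Step 11.
- What may go wrong: competitive γ-deprotonation of the enoate side chain would cause deconjugation or loss of the E geometry on quench. Proton transfer could also move the enolate towards C9.
- Fallback (carbonyl olefination plus alkene isomerisation instead of enolate chemistry): it sets out from 18 and returns at 21. Wittig methylenation of the C8 ketone gives the exocyclic 8(17)-alkene F5. A cobalt-hydride (hydrogen-atom-transfer) alkene isomerisation then moves the 1,1-disubstituted double bond by one position to the less hindered C7 side and gives 21.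

Step 15.
- What may go wrong: slow ligand exchange at the neopentyl C19-OH would lead to sluggish or undirected hydride delivery and poor facial selectivity. Retro-aldol loss of formaldehyde from the β-hydroxy ketone is also possible.
- Fallback (steric approach control on the protected ketone instead of directed delivery): it sets out from 22 and returns at 25. K-Selectride reduction of 22 at −78 °C by equatorial attack gives the axial 3-alcohol silyl ether F6. HF·pyridine then removes the silyl group and gives 25.

**Further compounds**
F1 | step 10 | (Z)-β-phenylthio trimethylsilyl enol ether from 13 | c1ccccc1SC/C=C(\O[Si](C)(C)C)CC/C=C(\C)CC[C@H]2O[C@@]2(C)CO[Si](C)(C)C(C)(C)C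
F2 | step 10 | bicyclic 11-phenylthio 8-ketone | CC(C)(C)[Si](C)(C)OC[C@@]1(C)[C@H]2CCC(=O)[C@@H](CSc3ccccc3)[C@]2(C)CC[C@H]1O
F3 | step 10 | bicyclic 11-phenylsulfinyl 8-ketone (sulfur configuration undefined) | CC(C)(C)[Si](C)(C)OC[C@@]1(C)[C@H]2CCC(=O)[C@@H](CS(=O)c3ccccc3)[C@]2(C)CC[C@H]1O
F4 | step 10 | bicyclic 9(11)-methylene 8-ketone | CC(C)(C)[Si](C)(C)OC[C@@]1(C)[C@H]2CCC(=O)C(=C)[C@]2(C)CC[C@H]1O
F5 | step 11 | methyl (13E)-19-(TBS-oxy)-3-hydroxylabda-8(17),13-dien-15-oate | CC(C)(C)[Si](C)(C)OC[C@@]1(C)[C@H]2CCC(=C)[C@@H](CC/C(C)=C/C(=O)OC)[C@]2(C)CC[C@H]1O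
F6 | step 15 | methyl (13E)-19-(TBS-oxy)-3-hydroxylabda-7,13-dien-15-oate with axial 3-OH (3S) | CC(C)(C)[Si](C)(C)OC[C@@]1(C)[C@H]2CC=C(C)[C@@H](CC/C(C)=C/C(=O)OC)[C@]2(C)CC[C@@H]1O
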